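**Retrosynthetic overview**

1. Feature: in ring B (carbocycle C4a–C5–C6–C7–C8–C8a) the tertiary carbinol C7, next to the C6 ketone, is bonded to C8, and this C7–C8 bond is homoallylic to the C8a=C1 enol ether of ring A (pyran O2–C1–C8a–C4a–C4–C3). This is the retron of a type 2 carbonyl-ene reaction between a C6/C7 1,2-diketone and a C8=C8a alkene with an allylic C1–H.
2. Endgame: δ-lactone ring C by translactonization of a cis-fused C7–O/C8 γ-lactone after C-acylation of its enolate with (S)-β-butyrolactone; C5–Cl by electrophilic chlorination of the pyranylidene ketone; ring A by gold-catalysed 6-endo closure of O1 onto the C3≡C4 alkyne.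
3. Key disconnection: C7–C8, closing ring B by an enantioselective type 2 carbonyl-ene reaction of an acyclic Z,Z-dienyl 1,2-diketone. It is run on the C5–H compound (chlorine is added afterwards), with O1 as a tert-butyldiphenylsilyl ether and the arm as an ethyl ester, because this precursor is accessible stereodefined in few steps.
4. Precursor: C4a–C4 by Pd-catalysed syn hydroalkynylation of an enynone with the side-chain dienyne (fixes C5=C4a); C4a–C8a by Sonogashira coupling of a vinyl iodide (syn hydrostannation of a 3-alkynoate, fixes C8=C8a) with a lactate-derived ynone; the diketone is unmasked last by acyloin oxidation.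
5. Ring order: B (step 15), then A and the γ-lactone (step 17), then δ-lactone C (step 20).

Key step: step 15

Remark: isochromene locants of the target (O2, C1, C3, C4, C4a, C5–C8, C8a; lactone atoms primed) are used for all intermediates.
Remark: C3′ lies between two carbonyl groups and equilibrates through the enol; it is assumed that the drawn (3′R) keto form is the one adopted under thermodynamic control, so no step sets it kinetically.

**Route**

Step 1
Reactants: 1 (S)-2-methylbutan-1-ol
Product: 3 ethyl (2E,4S)-2,4-dimethylhex-2-enoate, via (S)-2-methylbutanal 2 (not isolated)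
Conditions: (COCl)2, DMSO, CH2Cl2, −78 °C; Et3N, −78 → 0 °C; then Ph3P=C(CH3)CO2Et, 23 °C
Reagents that add atoms: ethyl 2-(triphenylphosphoranylidene)propanoate, CCOC(=O)C(C)=P(c1ccccc1)(c1ccccc1)c1ccccc1
Why: Swern oxidation gives the configurationally labile aldehyde 2, which is trapped at once at room temperature by the stabilized ylide in an E-selective Wittig olefination that leaves the stereocentre taken from 1 untouched.

Step 2
Reactants: 3 ethyl (2E,4S)-2,4-dimethylhex-2-enoate
Product: 4 (2E,4S)-2,4-dimethylhex-2-en-1-ol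
Conditions: i-Bu2AlH, CH2Cl2, −78 °C
Reagents that add atoms: none
Why: i-Bu2AlH reduces the conjugated ester 1,2-selectively to the allylic alcohol (ester reduction) without touching the alkene or the stereocentre.

Step 3
Reactants: 4 (2E,4S)-2,4-dimethylhex-2-en-1-ol
Product: 5 (2E,4S)-2,4-dimethylhex-2-enal
Conditions: MnO2, CH2Cl2, 23 °C
Reagents that add atoms: none
Why: MnO2 oxidizes allylic alcohols selectively (allylic oxidation) and should give the enal without E/Z isomerization or epimerization.

Step 4
Reactants: 5 (2E,4S)-2,4-dimethylhex-2-enal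
Product: 7 (3E,5E,7S)-5,7-dimethylnona-3,5-dien-1-yne, via silylated dienyne 6 (not isolated)
Conditions: (EtO)2P(O)CH2C≡CSiMe3, LiN(SiMe3)2, THF, −78 → 0 °C; then MeOH, K2CO3 (0.3 equiv), 23 °C
Reagents that add atoms: diethyl [3-(trimethylsilyl)prop-2-yn-1-yl]phosphonate, CCOP(=O)(CC#C[Si](C)(C)C)OCC
Why: Horner–Wadsworth–Emmons olefination of the enal with the lithiated propargylphosphonate should give the E,E-dienyne, and methanolic K2CO3 added to the same flask removes the alkynyl silyl group (protiodesilylation).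

Step 5
Reactants: 8 prop-2-yn-1-ol
Product: 9 tert-butyldiphenyl(prop-2-yn-1-yloxy)silane
Conditions: t-BuPh2SiCl, imidazole, CH2Cl2, 0 → 23 °C
Reagents that add atoms: tert-butyl(chloro)diphenylsilane, CC(C)(C)[Si](Cl)(c1ccccc1)c1ccccc1
Why: Standard silylation of a primary alcohol; this silyl ether is chosen because it survives the later acidic removal of the triethylsilyl group and is cleaved by fluoride only after the key step.

Step 6
Reactants: 9 tert-butyldiphenyl(prop-2-yn-1-yloxy)silane; 10 ethyl diazoacetate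
Product: 11 ethyl 5-[(tert-butyldiphenylsilyl)oxy]pent-3-ynoate
Conditions: CuI (5 mol %), MeCN, 23 °C
Reagents that add atoms: none
Why: CuI-catalysed coupling of a terminal alkyne with a diazoacetate (copper acetylide and copper carbene) gives the 3-alkynoate directly under base-free conditions, without the allenoate.

Step 7
Reactants: 11 ethyl 5-[(tert-butyldiphenylsilyl)oxy]pent-3-ynoate
Product: 13 ethyl (E)-5-[(tert-butyldiphenylsilyl)oxy]-4-iodopent-3-enoate, via vinylstannane 12 (not isolated)
Conditions: Bu3SnH, PdCl2(PPh3)2 (2 mol %), THF, 0 °C; then I2, CH2Cl2, 0 °C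
Reagents that add atoms: iodine, II; tributyltin hydride, CCCC[SnH](CCCC)CCCC (tin only in 12)
Why: Pd-catalysed hydrostannation is a syn addition that should place tin mainly on the alkyne carbon next to the silyloxymethyl group (the usual proximal preference of propargylic ethers), and iododestannylation with retention then gives the iodide with iodine cis to H and the ester arm cis to CH2OSi; the regioisomeric iodide is removed by chromatography.

Step 8
Reactants: 14 ethyl (S)-lactate
Product: 15 (S)-2-hydroxy-N-methoxy-N-methylpropanamide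
Conditions: MeNHOMe·HCl, i-PrMgCl, THF, −20 → 0 °C
Reagents that add atoms: N,O-dimethylhydroxylamine hydrochloride, CNOC.Cl
Why: Aminolysis of the ester by the chloromagnesium amide gives the N-methoxy-N-methylamide (Weinreb amide), tolerates the hydroxyl as its alkoxide and leaves the stereocentre, which is destroyed in step 14 in any case.

Step 9
Reactants: 15 (S)-2-hydroxy-N-methoxy-N-methylpropanamide
Product: 16 (S)-N-methoxy-N-methyl-2-[(triethylsilyl)oxy]propanamide
Conditions: Et3SiCl, imidazole, CH2Cl2, 0 °C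
Reagents that add atoms: chlorotriethylsilane, CC[Si](Cl)(CC)CC
Why: Silylation of the secondary alcohol as a triethylsilyl ether blocks 5-endo oxa-Michael closure of the later α′-hydroxy ynone to a furanone and is removable by mild acid in the presence of the tert-butyldiphenylsilyl ether.

Step 10
Reactants: 16 (S)-N-methoxy-N-methyl-2-[(triethylsilyl)oxy]propanamide
Product: 17 (S)-4-[(triethylsilyl)oxy]pent-1-yn-3-one
Conditions: HC≡CMgBr, THF, 0 °C; inverse quench into cold aqueous NaHSO4
Reagents that add atoms: ethynylmagnesium bromide, C#C[Mg]Br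
Why: Ketone synthesis from a Weinreb amide, in which the stable magnesium chelate prevents double addition and the acidic inverse quench avoids conjugate addition of the liberated amine to the terminal ynone.

Step 11
Reactants: 13 ethyl (E)-5-[(tert-butyldiphenylsilyl)oxy]-4-iodopent-3-enoate; 17 (S)-4-[(triethylsilyl)oxy]pent-1-yn-3-one
Product: 18 ethyl (3Z,8S)-4-{[(tert-butyldiphenylsilyl)oxy]methyl}-7-oxo-8-[(triethylsilyl)oxy]non-3-en-5-ynoate
Conditions: PdCl2(PPh3)2 (3 mol %), CuI (6 mol %), i-Pr2NEt (2 equiv), THF, 0 → 23 °C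
Reagents that add atoms: none
Why: Sonogashira coupling of the vinyl iodide with the terminal ynone proceeds with retention of alkene geometry, and a hindered tertiary amine at low temperature limits base-induced side reactions of the ynone and of the acidic ester arm.

Step 12
Reactants: 18 ethyl (3Z,8S)-4-{[(tert-butyldiphenylsilyl)oxy]methyl}-7-oxo-8-[(triethylsilyl)oxy]non-3-en-5-ynoate; 7 (3E,5E,7S)-5,7-dimethylnona-3,5-dien-1-yne
Product: 19 ethyl (3Z,5Z,8S)-4-{[(tert-butyldiphenylsilyl)oxy]methyl}-5-[(3E,5E,7S)-5,7-dimethylnona-3,5-dien-1-yn-1-yl]-7-oxo-8-[(triethylsilyl)oxy]nona-3,5-dienoate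
Conditions: Pd(OAc)2 (5 mol %), tris(2,6-dimethoxyphenyl)phosphine (5 mol %), benzene, 23 °C
Reagents that add atoms: none
Why: Pd-catalysed cross-coupling of a terminal donor alkyne with an alkynyl ketone acceptor is a syn hydroalkynylation in which the alkynyl group adds to the β-carbon C4a and hydrogen to C5 on the same side, so that the vinyl group (C8a) ends cis to the C6 carbonyl as the key step requires (any equilibration of 19 with its 2H-pyran valence isomer is harmless).

Step 13
Reactants: 19 ethyl (3Z,5Z,8S)-4-{[(tert-butyldiphenylsilyl)oxy]methyl}-5-[(3E,5E,7S)-5,7-dimethylnona-3,5-dien-1-yn-1-yl]-7-oxo-8-[(triethylsilyl)oxy]nona-3,5-dienoate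
Product: 20 ethyl (3Z,5Z,8S)-4-{[(tert-butyldiphenylsilyl)oxy]methyl}-5-[(3E,5E,7S)-5,7-dimethylnona-3,5-dien-1-yn-1-yl]-8-hydroxy-7-oxonona-3,5-dienoate
Conditions: pyridinium p-toluenesulfonate (0.2 equiv), MeOH–CH2Cl2, 0 °C
Reagents that add atoms: none
Why: Acid-catalysed methanolysis cleaves the triethylsilyl ether selectively (silyl ether solvolysis), the bulkier primary tert-butyldiphenylsilyl ether and the ester being stable to this weak acid.

Step 14
Reactants: 20 ethyl (3Z,5Z,8S)-4-{[(tert-butyldiphenylsilyl)oxy]methyl}-5-[(3E,5E,7S)-5,7-dimethylnona-3,5-dien-1-yn-1-yl]-8-hydroxy-7-oxonona-3,5-dienoate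
Product: 21 ethyl (3Z,5Z)-4-{[(tert-butyldiphenylsilyl)oxy]methyl}-5-[(3E,5E,7S)-5,7-dimethylnona-3,5-dien-1-yn-1-yl]-7,8-dioxonona-3,5-dienoate (ene precursor)
Conditions: Dess–Martin periodinane, NaHCO3, CH2Cl2, 0 → 23 °C; used at once
Reagents that add atoms: none
Why: Dess–Martin oxidation converts the acyloin to the 1,2-diketone under buffered, non-acidic conditions, so that the enophile is unmasked without an acid that could trigger a racemic Prins or ene closure.

Step 15
Reactants: 21 ethyl (3Z,5Z)-4-{[(tert-butyldiphenylsilyl)oxy]methyl}-5-[(3E,5E,7S)-5,7-dimethylnona-3,5-dien-1-yn-1-yl]-7,8-dioxonona-3,5-dienoate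
Product: 22 ethyl 2-[(1S,2Z,6S)-2-{[(tert-butyldiphenylsilyl)oxy]methylidene}-3-[(3E,5E,7S)-5,7-dimethylnona-3,5-dien-1-yn-1-yl]-6-hydroxy-6-methyl-5-oxocyclohex-3-en-1-yl]acetate (ring C1 = C8, ring C6 = C7 of the target)
Conditions: Cu(OTf)2 (10 mol %), 2,2′-(propane-2,2-diyl)bis[(4S)-4-tert-butyl-4,5-dihydro-1,3-oxazole] (11 mol %), 4 Å MS, CH2Cl2, −20 → 23 °C
Reagents that add atoms: none
Why: Proposed new method: an enantioselective intramolecular type 2 carbonyl-ene reaction of a 1,2-diketone with a conjugated dienyl alkene is not known; the diketone should chelate the divalent copper bis(oxazoline) complex through O6 and O7, which makes C7 the most electrophilic carbon, and C8 of the trisubstituted alkene adds to C7 while an allylic C1–H passes to O7 through a six-membered array (O7, C7, C8, C8a, C1, H), so that the C7–C8 bond, the tertiary alcohol and the C8a=C1 silyl enol ether arise in one event. The closest known reaction types are the Me2AlCl-promoted type 2 carbonyl-ene cyclizations of unsaturated aldehydes and ketones and the enantioselective ene reactions of pyruvates, glyoxylates and unsaturated α-keto esters catalysed by divalent copper bis(oxazoline) complexes. Ring B closes as a six-membered ring, exo with respect to the C7 carbonyl and endo with respect to the C8=C8a alkene, through a bicyclo[3.3.1]-like transition state that the Z C5=C4a bond pre-organizes by holding C7 next to C8. C8 is controlled relative to C7 by the alkene geometry, because hydrogen can be handed over only when O7 lies on the C1 side and the ester arm is cis to C1, which places the new hydroxyl cis to the arm; the absolute sense at C7 is controlled by the ligand, the (S,S) ligand being chosen by analogy with the face it shields in pyruvate chelates (its enantiomer serves if the sense is opposite). The step needs site selectivity for C7 over C6 and for C8 over C8a, which the ring size and the more substituted C8a (better able to carry positive charge) secure, and it needs enough nucleophilicity at C8 although the alkene is cross-conjugated with the enone, for which the twist about C4a–C8a enforced by allylic strain in the Z-dienone is relied on. Oxa-6π closure of the Z-dienone to a 2H-pyran is expected only as a reversible side equilibrium that returns the dienone with the arm again cis to C1.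

Step 16
Reactants: 22 ethyl 2-[(1S,2Z,6S)-2-{[(tert-butyldiphenylsilyl)oxy]methylidene}-3-[(3E,5E,7S)-5,7-dimethylnona-3,5-dien-1-yn-1-yl]-6-hydroxy-6-methyl-5-oxocyclohex-3-en-1-yl]acetate
Product: 23 ethyl 2-[(1S,2Z,6S)-3-[(3E,5E,7S)-5,7-dimethylnona-3,5-dien-1-yn-1-yl]-6-hydroxy-2-(hydroxymethylidene)-6-methyl-5-oxocyclohex-3-en-1-yl]acetate
Conditions: Bu4NF, AcOH, THF, 0 °C
Reagents that add atoms: none
Why: Fluoride cleaves the vinylogous silyl ester (silyl dienol ether) readily (desilylation), and acetic acid buffers the medium so that the hydroxymethylidene ketone is released in neutral form; C7 and C8 carry no acidic hydrogen and are not disturbed.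

Step 17
Reactants: 23 ethyl 2-[(1S,2Z,6S)-3-[(3E,5E,7S)-5,7-dimethylnona-3,5-dien-1-yn-1-yl]-6-hydroxy-2-(hydroxymethylidene)-6-methyl-5-oxocyclohex-3-en-1-yl]acetate
Product: 25 (7S,8S)-3-[(1E,3E,5S)-3,5-dimethylhepta-1,3-dien-1-yl]-7-methyl-7,8-dihydro-6H-isochromen-6-one in which O7 and the C8 CH2C(=O) arm form a cis-fused γ-lactone, via pyran hydroxy ester 24 (not isolated)
Conditions: Ph3PAuNTf2 (5 mol %), camphorsulfonic acid (0.2 equiv), CH2Cl2, 23 → 40 °C
Reagents that add atoms: none
Why: The cationic monovalent gold complex activates the C3≡C4 alkyne for 6-endo-dig attack of the enol oxygen O1 at C3, where the dienyl group stabilizes positive charge (gold-catalysed cycloisomerization as with 2-alkynylbenzaldehydes), and the acid co-catalyst then closes the γ-lactone between the C7 hydroxyl and the ester arm (lactonization), which is possible only for the cis relationship set in step 15.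

Step 18
Reactants: 25 the cis-fused γ-lactone pyranylidene ketone
Product: 26 5-chloro derivative of 25
Conditions: N-chlorosuccinimide, MeCN, 0 °C, dark
Reagents that add atoms: N-chlorosuccinimide, O=C1CCC(=O)N1Cl
Why: Electrophilic chlorination of the pyranylidene ketone (a vinylogous 4-pyranone) should occur at C5, the only position whose attack gives an aromatic pyrylium intermediate, as in the known C5 halogenation of azaphilones, and it is done before the nucleophilic β-keto lactone is present.

Step 19
Reactants: 26 5-chloro γ-lactone; 27 (S)-β-butyrolactone [(S)-4-methyloxetan-2-one]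
Product: 29 lactone 26 carrying a (3S)-3-hydroxybutanoyl group on the lactone α-carbon, via lithium enolate 28 (not isolated)
Conditions: LiN(SiMe3)2, THF, −78 °C; then 27, −78 → −40 °C; AcOH quench
Reagents that add atoms: none
Why: Claisen-type C-acylation of the lithium lactone enolate by the β-lactone, which hard lithium enolates attack at the acyl carbon (acyl–oxygen cleavage), so that the C6′ stereocentre of 27 is retained and the released alkoxide neutralizes the more acidic β-keto lactone; the new α-centre is epimerizable and of no consequence.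

Step 20
Reactants: 29 α-(3-hydroxybutanoyl) γ-lactone
Product: 30 (7S,8S)-5-chloro-3-[(1E,3E,5S)-3,5-dimethylhepta-1,3-dien-1-yl]-7-hydroxy-7-methyl-8-[(3R,6S)-6-methyl-2,4-dioxooxan-3-yl]-7,8-dihydro-6H-isochromen-6-one
Conditions: camphorsulfonic acid (0.1 equiv), CH2Cl2, 23 °C
Reagents that add atoms: none
Why: Acid-catalysed translactonization in which the secondary C6′ hydroxyl adds to the activated β-keto lactone carbonyl through a six-membered ring and the tertiary C7 oxygen leaves, the equilibrium being expected to favour the enolizable six-membered β-keto-δ-lactone with a secondary ester linkage; C6′, C7 and C8 are untouched and C3′ settles by enolization.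

**Compound list**

1 | (S)-2-methylbutan-1-ol | CC[C@H](C)CO | starting material
2 | (S)-2-methylbutanal | CC[C@H](C)C=O | intermediate
3 | ethyl (2E,4S)-2,4-dimethylhex-2-enoate | CCOC(=O)/C(C)=C/[C@@H](C)CC | intermediate
4 | (2E,4S)-2,4-dimethylhex-2-en-1-ol | OC/C(C)=C/[C@@H](C)CC | intermediate
5 | (2E,4S)-2,4-dimethylhex-2-enal | O=C/C(C)=C/[C@@H](C)CC | intermediate
6 | trimethyl[(3E,5E,7S)-5,7-dimethylnona-3,5-dien-1-yn-1-yl]silane | C[Si](C)(C)C#C/C=C/C(C)=C/[C@@H](C)CC | intermediate
7 | (3E,5E,7S)-5,7-dimethylnona-3,5-dien-1-yne | C#C/C=C/C(C)=C/[C@@H](C)CC | intermediate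
8 | prop-2-yn-1-ol | C#CCO | starting material
9 | tert-butyldiphenyl(prop-2-yn-1-yloxy)silane | C#CCO[Si](c1ccccc1)(c1ccccc1)C(C)(C)C | intermediate
10 | ethyl diazoacetate | CCOC(=O)C=[N+]=[N-] | starting material
11 | ethyl 5-[(tert-butyldiphenylsilyl)oxy]pent-3-ynoate | CCOC(=O)CC#CCO[Si](c1ccccc1)(c1ccccc1)C(C)(C)C | intermediate
12 | ethyl (E)-5-[(tert-butyldiphenylsilyl)oxy]-4-(tributylstannyl)pent-3-enoate | CCCC[Sn](CCCC)(CCCC)/C(CO[Si](c1ccccc1)(c1ccccc1)C(C)(C)C)=C/CC(=O)OCC | intermediate
13 | ethyl (E)-5-[(tert-butyldiphenylsilyl)oxy]-4-iodopent-3-enoate | CCOC(=O)C/C=C(/I)CO[Si](c1ccccc1)(c1ccccc1)C(C)(C)C | intermediate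
14 | ethyl (S)-lactate | CCOC(=O)[C@H](C)O | starting material
15 | (S)-2-hydroxy-N-methoxy-N-methylpropanamide | C[C@H](O)C(=O)N(C)OC | intermediate
16 | (S)-N-methoxy-N-methyl-2-[(triethylsilyl)oxy]propanamide | C[C@H](O[Si](CC)(CC)CC)C(=O)N(C)OC | intermediate
17 | (S)-4-[(triethylsilyl)oxy]pent-1-yn-3-one | C[C@H](O[Si](CC)(CC)CC)C(=O)C#C | intermediate
18 | ethyl (3Z,8S)-4-{[(tert-butyldiphenylsilyl)oxy]methyl}-7-oxo-8-[(triethylsilyl)oxy]non-3-en-5-ynoate | CCOC(=O)C/C=C(/C#CC(=O)[C@H](C)O[Si](CC)(CC)CC)CO[Si](c1ccccc1)(c1ccccc1)C(C)(C)C | intermediate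
19 | ethyl (3Z,5Z,8S)-4-{[(tert-butyldiphenylsilyl)oxy]methyl}-5-[(3E,5E,7S)-5,7-dimethylnona-3,5-dien-1-yn-1-yl]-7-oxo-8-[(triethylsilyl)oxy]nona-3,5-dienoate | C[C@H](O[Si](CC)(CC)CC)C(=O)/C=C(/C#C/C=C/C(C)=C/[C@@H](C)CC)C(/CO[Si](c1ccccc1)(c1ccccc1)C(C)(C)C)=C/CC(=O)OCC | intermediate
20 | ethyl (3Z,5Z,8S)-4-{[(tert-butyldiphenylsilyl)oxy]methyl}-5-[(3E,5E,7S)-5,7-dimethylnona-3,5-dien-1-yn-1-yl]-8-hydroxy-7-oxonona-3,5-dienoate | C[C@H](O)C(=O)/C=C(/C#C/C=C/C(C)=C/[C@@H](C)CC)C(/CO[Si](c1ccccc1)(c1ccccc1)C(C)(C)C)=C/CC(=O)OCC | intermediate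
21 | ethyl (3Z,5Z)-4-{[(tert-butyldiphenylsilyl)oxy]methyl}-5-[(3E,5E,7S)-5,7-dimethylnona-3,5-dien-1-yn-1-yl]-7,8-dioxonona-3,5-dienoate (ene precursor) | CC(=O)C(=O)/C=C(/C#C/C=C/C(C)=C/[C@@H](C)CC)C(/CO[Si](c1ccccc1)(c1ccccc1)C(C)(C)C)=C/CC(=O)OCC | intermediate
22 | ethyl 2-[(1S,2Z,6S)-2-{[(tert-butyldiphenylsilyl)oxy]methylidene}-3-[(3E,5E,7S)-5,7-dimethylnona-3,5-dien-1-yn-1-yl]-6-hydroxy-6-methyl-5-oxocyclohex-3-en-1-yl]acetate (ene product) | CC[C@H](C)/C=C(C)/C=C/C#CC1=CC(=O)[C@@](C)(O)[C@@H](CC(=O)OCC)/C1=C/O[Si](c2ccccc2)(c2ccccc2)C(C)(C)C | intermediate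
23 | ethyl 2-[(1S,2Z,6S)-3-[(3E,5E,7S)-5,7-dimethylnona-3,5-dien-1-yn-1-yl]-6-hydroxy-2-(hydroxymethylidene)-6-methyl-5-oxocyclohex-3-en-1-yl]acetate | CC[C@H](C)/C=C(C)/C=C/C#CC1=CC(=O)[C@@](C)(O)[C@@H](CC(=O)OCC)/C1=C/O | intermediate
24 | ethyl 2-[(7S,8S)-3-[(1E,3E,5S)-3,5-dimethylhepta-1,3-dien-1-yl]-7-hydroxy-7-methyl-6-oxo-7,8-dihydro-6H-isochromen-8-yl]acetate | CC[C@H](C)/C=C(C)/C=C/C1=CC2=CC(=O)[C@@](C)(O)[C@@H](CC(=O)OCC)C2=CO1 | intermediate
25 | (7S,8S)-3-[(1E,3E,5S)-3,5-dimethylhepta-1,3-dien-1-yl]-7-methyl-7,8-dihydro-6H-isochromen-6-one with O7 and the C8 CH2C(=O) arm joined as a cis-fused γ-lactone | CC[C@H](C)/C=C(C)/C=C/C1=CC2=CC(=O)[C@@]3(C)OC(=O)C[C@H]3C2=CO1 | intermediate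
26 | 5-chloro derivative of γ-lactone 25 | CC[C@H](C)/C=C(C)/C=C/C1=CC2=C(Cl)C(=O)[C@@]3(C)OC(=O)C[C@H]3C2=CO1 | intermediate
27 | (S)-β-butyrolactone, (S)-4-methyloxetan-2-one | C[C@H]1CC(=O)O1 | starting material
28 | lithium enolate of lactone 26 | CC[C@H](C)/C=C(C)/C=C/C1=CC2=C(Cl)C(=O)[C@@]3(C)OC([O-])=C[C@H]3C2=CO1.[Li+] | intermediate
29 | lactone 26 with a (3S)-3-hydroxybutanoyl group on the lactone α-carbon (α-centre unassigned) | CC[C@H](C)/C=C(C)/C=C/C1=CC2=C(Cl)C(=O)[C@@]3(C)OC(=O)C(C(=O)C[C@H](C)O)[C@H]3C2=CO1 | intermediate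
30 | (7S,8S)-5-chloro-3-[(1E,3E,5S)-3,5-dimethylhepta-1,3-dien-1-yl]-7-hydroxy-7-methyl-8-[(3R,6S)-6-methyl-2,4-dioxooxan-3-yl]-7,8-dihydro-6H-isochromen-6-one | CC[C@H](C)/C=C(C)/C=C/C1=CC2=C(Cl)C(=O)[C@@](C)(O)[C@@H]([C@@H]3C(=O)C[C@H](C)OC3=O)C2=CO1 | target

**Step count and risks**

Total steps: 20. Longest linear sequence: 13 steps (for example steps 5, 6, 7, 11–20).

Steps most likely to fail:

1. Step 15 (proposed new method). The C8=C8a alkene, cross-conjugated with the enone, may be too weak a nucleophile for the chelated C7 carbonyl, so that the diketone rests as its 2H-pyran valence isomer or decomposes; facial selectivity at C7 may also be poor.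
 Fallback, by known azaphilone chemistry without an ene step: it sets out from dienyne 7 and β-lactone 27 and comes back to the route at 29. Sonogashira coupling of 7 with 6-bromo-2,4-dihydroxy-3-methylbenzaldehyde (PdCl2(PPh3)2, CuI, Et3N) would give alkynylbenzaldehyde F1. Hydroxylative dearomatization with [Cu(CH3CN)4]PF6, O2 and the sparteine enantiomer that leads to the 7S series, followed by buffered cycloisomerization, would give azaphilone F2, and N-chlorosuccinimide the 5-chloro azaphilone F3. Separately, Claisen condensation of 27 with the lithium enolate of tert-butyl acetate would give hydroxy keto ester F4, silylated with t-BuMe2SiCl to silyl ether F5. Heating F3 with F5 and Et3N in toluene (acyl ketene transfer to the C7 hydroxyl, then Knoevenagel condensation on the C8 carbonyl) would give angular butenolide F6. Conjugate reduction of its doubly activated C8=C bond with [(Ph3P)CuH]6 should deliver hydrogen to C8 from the face that keeps the five-membered lactone cis-fused, giving silylated keto lactone F7, and HF·pyridine would give 29.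

2. Step 19. Acylation by the β-lactone may be slower than decay of the lactone enolate (proton transfer from the side-chain methyl, addition to the electrophilic C1 of the pyran), or the β-lactone may open by alkyl–oxygen cleavage.
 Fallback, aldol addition and oxidation in place of the Claisen acylation: it sets out from 26 and comes back at 29. Ethyl (S)-3-hydroxybutanoate would be silylated with Et3SiCl to silyl ester F8 and reduced with i-Bu2AlH at −78 °C to aldehyde F9. Enolate 28, made from 26 as in step 19, should add to F9 at −78 °C, far faster than to a β-lactone, to give aldol F10. Dess–Martin oxidation would give keto lactone F11, and pyridinium p-toluenesulfonate in MeOH would remove the triethylsilyl group to give 29.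

3. Step 12. Alkynyl transfer to the hindered, vinyl-substituted ynone may be slow, so that head-to-tail dimerization of the donor alkyne or base-type isomerization of the ester arm takes over.
 Fallback, stereoselective sequential cross-coupling of a 1,1-dibromoalkene: it sets out from ynone 17, dienyne 7 and stannane 12 (isolated in step 7 before the iodine quench) and comes back at 19. Bromination of 17 (N-bromosuccinimide, AgNO3) would give bromoynone F12, and conjugate addition of HBr (LiBr, AcOH) the dibromoenone F13. Sonogashira coupling of F13 with 7 should occur at the bromine trans to the carbonyl and give bromoenynone F14 with bromine cis to the carbonyl. Stille coupling of F14 with 12 (Pd2(dba)3, AsPh3, CuI), with retention at both partners, would give 19.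

**Further compounds**

F1 | step 15 | 2,4-dihydroxy-3-methyl-6-[(3E,5E,7S)-5,7-dimethylnona-3,5-dien-1-yn-1-yl]benzaldehyde | CC[C@H](C)/C=C(C)/C=C/C#Cc1cc(O)c(C)c(O)c1C=O
F2 | step 15 | (7R)-3-[(1E,3E,5S)-3,5-dimethylhepta-1,3-dien-1-yl]-7-hydroxy-7-methyl-6H-isochromene-6,8(7H)-dione (same spatial arrangement at C7 as 30) | CC[C@H](C)/C=C(C)/C=C/C1=CC2=CC(=O)[C@@](C)(O)C(=O)C2=CO1
F3 | step 15 | (7S)-5-chloro-3-[(1E,3E,5S)-3,5-dimethylhepta-1,3-dien-1-yl]-7-hydroxy-7-methyl-6H-isochromene-6,8(7H)-dione | CC[C@H](C)/C=C(C)/C=C/C1=CC2=C(Cl)C(=O)[C@@](C)(O)C(=O)C2=CO1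
F4 | step 15 | tert-butyl (S)-5-hydroxy-3-oxohexanoate | C[C@H](O)CC(=O)CC(=O)OC(C)(C)C
F5 | step 15 | tert-butyl (S)-5-[(tert-butyldimethylsilyl)oxy]-3-oxohexanoate | C[C@H](O[Si](C)(C)C(C)(C)C)CC(=O)CC(=O)OC(C)(C)C
F6 | step 15 | angular butenolide: F3 with O7 and C8 bridged by C(=O)–C(acyl)= (C8=C double bond), acyl = (S)-3-[(tert-butyldimethylsilyl)oxy]butanoyl | CC[C@H](C)/C=C(C)/C=C/C1=CC2=C(Cl)C(=O)[C@@]3(C)OC(=O)C(C(=O)C[C@H](C)O[Si](C)(C)C(C)(C)C)=C3C2=CO1
F7 | step 15 | tert-butyldimethylsilyl ether of 29 | CC[C@H](C)/C=C(C)/C=C/C1=CC2=C(Cl)C(=O)[C@@]3(C)OC(=O)C(C(=O)C[C@H](C)O[Si](C)(C)C(C)(C)C)[C@H]3C2=CO1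
F8 | step 19 | ethyl (S)-3-[(triethylsilyl)oxy]butanoate | CCOC(=O)C[C@H](C)O[Si](CC)(CC)CC
F9 | step 19 | (S)-3-[(triethylsilyl)oxy]butanal | O=CC[C@H](C)O[Si](CC)(CC)CC
F10 | step 19 | aldol adduct: lactone 26 with a (3S)-1-hydroxy-3-[(triethylsilyl)oxy]butyl group on the lactone α-carbon | CC[C@H](C)/C=C(C)/C=C/C1=CC2=C(Cl)C(=O)[C@@]3(C)OC(=O)C(C(O)C[C@H](C)O[Si](CC)(CC)CC)[C@H]3C2=CO1
F11 | step 19 | triethylsilyl ether of 29 | CC[C@H](C)/C=C(C)/C=C/C1=CC2=C(Cl)C(=O)[C@@]3(C)OC(=O)C(C(=O)C[C@H](C)O[Si](CC)(CC)CC)[C@H]3C2=CO1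
F12 | step 12 | (S)-1-bromo-4-[(triethylsilyl)oxy]pent-1-yn-3-one | C[C@H](O[Si](CC)(CC)CC)C(=O)C#CBr
F13 | step 12 | (S)-1,1-dibromo-4-[(triethylsilyl)oxy]pent-1-en-3-one | C[C@H](O[Si](CC)(CC)CC)C(=O)C=C(Br)Br
F14 | step 12 | (2S,4Z,8E,10E,12S)-5-bromo-10,12-dimethyl-2-[(triethylsilyl)oxy]tetradeca-4,8,10-trien-6-yn-3-one | C[C@H](O[Si](CC)(CC)CC)C(=O)/C=C(\Br)C#C/C=C/C(C)=C/[C@@H](C)CC
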